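Feature: in the oxolane ring (O1, C2, C3, C4, C5), C2 bears both O1 and ring A (4-hydroxy-3-methoxyphenyl), so it is an aldehyde-level carbon. Its neighbour C3 bears a methyl group that can be read as a reduced formyl group, which makes C2–C3 the bond of an aldol between an O1=C2 oxocarbenium ion and an enol.
Retrosynthesis: the C3 methyl goes back to CHO. C2–C3 is cut and the enol oxygen is tied to C2, so the oxolane becomes a 2-aryl-4,5-dihydro-1,3-dioxepine. The enol ether alkene is moved back to the allylic position, the two acetal C–O bonds (one of them O1–C2) are cut, and last C4–C7′ to the benzylic carbon of ring B (4-hydroxy-3,5-dimethoxyphenyl).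
Forward: C4–C7′ forms by Stille coupling on a cis-stannylated butenediol and O1–C2 by acetalisation to the seven-membered ring. The alkene shift and the contraction to the five-membered ring follow, then CHO to CH3 and debenzylation.
Stereochemistry: C4 (R) comes from a chiral nickel hydride in the alkene shift. C3 and C2 follow from C4 in the reversible contraction, which settles on the all-trans (2R,3R,4R) array; later steps touch no stereocentre.

Key step: step 8

Assumption: which antipode of the diphosphine delivers (5R) in a 5-arylmethyl substrate has to be fixed by experiment; (R,R)-Me-DuPHOS is written for the antipode that does.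

Step 1
Reactants: 1 syringaldehyde (4-hydroxy-3,5-dimethoxybenzaldehyde)
Product: 2 4-(benzyloxy)-3,5-dimethoxybenzaldehyde
Conditions: BnBr, K2CO3, DMF, 50 °C
Reagents that add atoms: benzyl bromide, BrCc1ccccc1
Why: Williamson ether synthesis in which the phenoxide of 1 is alkylated by the benzylic bromide, giving an aryl benzyl ether that is inert to every later reagent until the closing hydrogenolysis.

Step 2
Reactants: 2 4-(benzyloxy)-3,5-dimethoxybenzaldehyde
Product: 3 [4-(benzyloxy)-3,5-dimethoxyphenyl]methanol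
Conditions: NaBH4, MeOH, 0 °C
Reagents that add atoms: none
Why: Borohydride reduction of an aromatic aldehyde to the benzylic alcohol, with no other reducible group present.

Step 3
Reactants: 3 [4-(benzyloxy)-3,5-dimethoxyphenyl]methanol
Product: 4 2-(benzyloxy)-5-(bromomethyl)-1,3-dimethoxybenzene
Conditions: PBr3, CH2Cl2, 0 °C
Reagents that add atoms: phosphorus tribromide, BrP(Br)Br
Why: Bromination of an electron-rich benzylic alcohol through its phosphite ester is fast at 0 °C and spares the aryl ethers, and the labile bromide is used without storage.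

Step 4
Reactants: 5 but-2-yne-1,4-diol
Product: 6 (E)-2-(tributylstannyl)but-2-ene-1,4-diol (the two CH2OH groups cis)
Conditions: Bu3SnH, Pd(PPh3)4 (1 mol %), THF, 0 °C to rt
Reagents that add atoms: tributyltin hydride, CCCC[SnH](CCCC)CCCC
Why: Palladium-catalysed hydrostannation, in which zerovalent palladium inserts into Sn–H and delivers H and Sn to the same face of the symmetrical alkyne, so there is no regiochemical question and the two CH2OH groups end up cis, as the later ring closure demands.

Step 5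
Reactants: 6 (E)-2-(tributylstannyl)but-2-ene-1,4-diol; 4 2-(benzyloxy)-5-(bromomethyl)-1,3-dimethoxybenzene
Product: 7 (Z)-2-{[4-(benzyloxy)-3,5-dimethoxyphenyl]methyl}but-2-ene-1,4-diol
Conditions: Pd2(dba)3 (2.5 mol %), AsPh3 (20 mol %), CuI (10 mol %), DMF, 50 °C
Reagents that add atoms: none
Why: Stille coupling of a benzylic bromide with an alkenylstannane forms the future C4–C7′ bond with retention of the alkene geometry, and the neutral conditions tolerate the free hydroxy groups.

Step 6
Reactants: 7 (Z)-2-{[4-(benzyloxy)-3,5-dimethoxyphenyl]methyl}but-2-ene-1,4-diol; 8 4-(benzyloxy)-3-methoxybenzaldehyde (O-benzylvanillin)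
Product: 9 2-[4-(benzyloxy)-3-methoxyphenyl]-5-{[4-(benzyloxy)-3,5-dimethoxyphenyl]methyl}-4,7-dihydro-1,3-dioxepine (racemic at C2)
Conditions: PPTS (5 mol %), toluene, reflux, Dean–Stark trap
Reagents that add atoms: none
Why: Acid-catalysed acetalisation with azeotropic removal of water closes the seven-membered ring as it does for cis-but-2-ene-1,4-diol itself, and the new acetal centre need not be controlled because step 8 erases it.

Step 7
Reactants: 9 2-[4-(benzyloxy)-3-methoxyphenyl]-5-{[4-(benzyloxy)-3,5-dimethoxyphenyl]methyl}-4,7-dihydro-1,3-dioxepine (racemic at C2)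
Product: 10 (5R)-2-[4-(benzyloxy)-3-methoxyphenyl]-5-{[4-(benzyloxy)-3,5-dimethoxyphenyl]methyl}-4,5-dihydro-1,3-dioxepine (configuration at C2 left open)
Conditions: NiBr2[(R,R)-Me-DuPHOS] (3 mol %), LiBHEt3 (3 mol %), THF, −40 to −20 °C
Reagents that add atoms: none
Why: Asymmetric alkene isomerisation by a nickel hydride, known for 5-alkyl-4,7-dihydro-1,3-dioxepines: Ni–H places H on the substituted carbon C5 and Ni on C6, syn β-hydride elimination toward C7 releases the enol ether, and the twofold-symmetric diphosphine chooses the alkene face so that C5 becomes R.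

Step 8
Reactants: 10 (5R)-2-[4-(benzyloxy)-3-methoxyphenyl]-5-{[4-(benzyloxy)-3,5-dimethoxyphenyl]methyl}-4,5-dihydro-1,3-dioxepine
Product: 13 (2R,3R,4R)-2-[4-(benzyloxy)-3-methoxyphenyl]-4-{[4-(benzyloxy)-3,5-dimethoxyphenyl]methyl}oxolane-3-carbaldehyde, via oxocarbenium silyl enol ether 11 (not isolated), via 2,3-cis aldehyde 12 (not isolated)
Conditions: TMSOTf (10 mol %), CH2Cl2, −78 °C, then −30 °C; Et3N quench at −78 °C
Reagents that add atoms: none
Why: TMSOTf silylates the enol ether oxygen (dioxepine O1) of 10 and the C2–O1 bond breaks, giving a (Z)-silyl enol ether tethered to an O3=C2 oxocarbenium ion conjugated with the 4-benzyloxy-3-methoxyphenyl ring (11), at which point the acetal configuration is lost. The enol α-carbon (dioxepine C6, oxolane C3) then adds to C2 in an intramolecular Mukaiyama aldol-type step and the silyl group is handed on; this is the known Lewis-acid rearrangement of 4,5-dihydro-1,3-dioxepines to oxolane-3-carbaldehydes, a relative of the Petasis–Ferrier rearrangement. The only ring closed is the oxolane, in a 5-(enolexo)-endo-trig mode, with the O=C2 bond inside the new ring and the enol C=C outside it. C3 is set by C4, because allylic strain in the Z enol ether turns the C4–H bond into the enol plane so that C2 arrives anti to the arylmethyl group. C2 should first appear cis to the formyl group (12) under kinetic control and is corrected on warming, since the donor aryl ring lets C2–C3 reopen to 11 until the all-trans isomer 13 collects. The step needs three selectivities: ionisation at the enol oxygen (the other mode gives a poorer vinyloxy cation and is a reversible dead end), C- over O-recombination (O-attack only returns 10), and no attack of ring B on C2 (held back by catalytic acid, the low temperature ceiling and the cold amine quench).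

Step 9
Reactants: 13 (2R,3R,4R)-2-[4-(benzyloxy)-3-methoxyphenyl]-4-{[4-(benzyloxy)-3,5-dimethoxyphenyl]methyl}oxolane-3-carbaldehyde
Product: 14 [(2R,3S,4R)-2-[4-(benzyloxy)-3-methoxyphenyl]-4-{[4-(benzyloxy)-3,5-dimethoxyphenyl]methyl}oxolan-3-yl]methanol
Conditions: NaBH4, MeOH–THF, 0 °C
Reagents that add atoms: none
Why: Borohydride reduction is fast at 0 °C, so the β-alkoxy aldehyde is consumed before it can epimerise or lose the ring oxygen by β-elimination, and the change of the C3 descriptor to S is only a change of priorities.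

Step 10
Reactants: 14 [(2R,3S,4R)-2-[4-(benzyloxy)-3-methoxyphenyl]-4-{[4-(benzyloxy)-3,5-dimethoxyphenyl]methyl}oxolan-3-yl]methanol
Product: 15 [(2R,3S,4R)-2-[4-(benzyloxy)-3-methoxyphenyl]-4-{[4-(benzyloxy)-3,5-dimethoxyphenyl]methyl}oxolan-3-yl]methyl 4-methylbenzenesulfonate
Conditions: TsCl, Et3N, DMAP (cat.), CH2Cl2, 0 °C to rt
Reagents that add atoms: p-toluenesulfonyl chloride, Cc1ccc(cc1)S(Cl)(=O)=O
Why: Sulfonylation of the only free hydroxy group, a primary alcohol, under standard amine-base conditions that leave all ethers untouched.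

Step 11
Reactants: 15 [(2R,3S,4R)-2-[4-(benzyloxy)-3-methoxyphenyl]-4-{[4-(benzyloxy)-3,5-dimethoxyphenyl]methyl}oxolan-3-yl]methyl 4-methylbenzenesulfonate
Product: 16 (2R,3R,4R)-2-[4-(benzyloxy)-3-methoxyphenyl]-4-{[4-(benzyloxy)-3,5-dimethoxyphenyl]methyl}-3-methyloxolane
Conditions: LiBHEt3, THF, 0 °C to rt
Reagents that add atoms: none
Why: SN2 displacement of a primary tosylate by the strongly nucleophilic hydride of LiBHEt3 copes with β-branching, takes place at a non-stereogenic carbon and spares aryl and benzylic ethers at room temperature.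

Step 12
Reactants: 16 (2R,3R,4R)-2-[4-(benzyloxy)-3-methoxyphenyl]-4-{[4-(benzyloxy)-3,5-dimethoxyphenyl]methyl}-3-methyloxolane
Product: 17 4-{[(3R,4R,5R)-5-(4-hydroxy-3-methoxyphenyl)-4-methyloxolan-3-yl]methyl}-2,6-dimethoxyphenol (CID53359708)
Conditions: H2 (1 atm), 10% Pd/C, EtOAc–EtOH, rt
Reagents that add atoms: none
Why: Catalytic hydrogenolysis cleaves the two aryl benzyl ethers much faster than the secondary benzylic C2–O1 bond under neutral conditions at one atmosphere, so the reaction is stopped once two equivalents of hydrogen are taken up.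

Compound list
1 | syringaldehyde (4-hydroxy-3,5-dimethoxybenzaldehyde) | COc1cc(C=O)cc(OC)c1O | starting material
2 | 4-(benzyloxy)-3,5-dimethoxybenzaldehyde | COc1cc(C=O)cc(OC)c1OCc1ccccc1 | intermediate
3 | [4-(benzyloxy)-3,5-dimethoxyphenyl]methanol | COc1cc(CO)cc(OC)c1OCc1ccccc1 | intermediate
4 | 2-(benzyloxy)-5-(bromomethyl)-1,3-dimethoxybenzene | COc1cc(CBr)cc(OC)c1OCc1ccccc1 | intermediate
5 | but-2-yne-1,4-diol | OCC#CCO | starting material
6 | (E)-2-(tributylstannyl)but-2-ene-1,4-diol | OC/C([Sn](CCCC)(CCCC)CCCC)=C\CO | intermediate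
7 | (Z)-2-{[4-(benzyloxy)-3,5-dimethoxyphenyl]methyl}but-2-ene-1,4-diol | OC/C(Cc1cc(OC)c(OCc2ccccc2)c(OC)c1)=C\CO | intermediate
8 | 4-(benzyloxy)-3-methoxybenzaldehyde (O-benzylvanillin) | COc1cc(C=O)ccc1OCc1ccccc1 | starting material
9 | 2-[4-(benzyloxy)-3-methoxyphenyl]-5-{[4-(benzyloxy)-3,5-dimethoxyphenyl]methyl}-4,7-dihydro-1,3-dioxepine, racemic at C2 | COc1cc(C2OCC=C(Cc3cc(OC)c(OCc4ccccc4)c(OC)c3)CO2)ccc1OCc1ccccc1 | intermediate
10 | (5R)-2-[4-(benzyloxy)-3-methoxyphenyl]-5-{[4-(benzyloxy)-3,5-dimethoxyphenyl]methyl}-4,5-dihydro-1,3-dioxepine, C2 left open | COc1cc(C2OC[C@H](Cc3cc(OC)c(OCc4ccccc4)c(OC)c3)C=CO2)ccc1OCc1ccccc1 | intermediate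
11 | {[4-(benzyloxy)-3-methoxyphenyl]methylidene}[(2R,3Z)-2-{[4-(benzyloxy)-3,5-dimethoxyphenyl]methyl}-4-(trimethylsilyloxy)but-3-en-1-yl]oxonium triflate | COc1cc(C=[O+]C[C@H](Cc2cc(OC)c(OCc3ccccc3)c(OC)c2)/C=C\O[Si](C)(C)C)ccc1OCc1ccccc1.[O-]S(=O)(=O)C(F)(F)F | intermediate
12 | (2S,3R,4R)-2-[4-(benzyloxy)-3-methoxyphenyl]-4-{[4-(benzyloxy)-3,5-dimethoxyphenyl]methyl}oxolane-3-carbaldehyde (2,3-cis, 3,4-trans) | COc1cc([C@H]2OC[C@H](Cc3cc(OC)c(OCc4ccccc4)c(OC)c3)[C@H]2C=O)ccc1OCc1ccccc1 | intermediate
13 | (2R,3R,4R)-2-[4-(benzyloxy)-3-methoxyphenyl]-4-{[4-(benzyloxy)-3,5-dimethoxyphenyl]methyl}oxolane-3-carbaldehyde (all-trans) | COc1cc([C@@H]2OC[C@H](Cc3cc(OC)c(OCc4ccccc4)c(OC)c3)[C@H]2C=O)ccc1OCc1ccccc1 | intermediate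
14 | [(2R,3S,4R)-2-[4-(benzyloxy)-3-methoxyphenyl]-4-{[4-(benzyloxy)-3,5-dimethoxyphenyl]methyl}oxolan-3-yl]methanol | COc1cc([C@@H]2OC[C@H](Cc3cc(OC)c(OCc4ccccc4)c(OC)c3)[C@H]2CO)ccc1OCc1ccccc1 | intermediate
15 | [(2R,3S,4R)-2-[4-(benzyloxy)-3-methoxyphenyl]-4-{[4-(benzyloxy)-3,5-dimethoxyphenyl]methyl}oxolan-3-yl]methyl 4-methylbenzenesulfonate | COc1cc([C@@H]2OC[C@H](Cc3cc(OC)c(OCc4ccccc4)c(OC)c3)[C@H]2COS(=O)(=O)c5ccc(C)cc5)ccc1OCc1ccccc1 | intermediate
16 | (2R,3R,4R)-2-[4-(benzyloxy)-3-methoxyphenyl]-4-{[4-(benzyloxy)-3,5-dimethoxyphenyl]methyl}-3-methyloxolane | COc1cc([C@@H]2OC[C@H](Cc3cc(OC)c(OCc4ccccc4)c(OC)c3)[C@H]2C)ccc1OCc1ccccc1 | intermediate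
17 | 4-{[(3R,4R,5R)-5-(4-hydroxy-3-methoxyphenyl)-4-methyloxolan-3-yl]methyl}-2,6-dimethoxyphenol | COc1cc([C@@H]2OC[C@H](Cc3cc(OC)c(O)c(OC)c3)[C@H]2C)ccc1O | target

Total steps: 12. Longest linear sequence: 11 steps (1, 2, 3, 4, 7, 9, 10, 13, 14, 15, 16, 17); step 4 lies on the one-step side branch.

Steps most likely to fail

**Step 7.** Substrate 9 is a racemate, and its only stereocentre, C2, already makes the two alkene faces different, so the ligand and the acetal centre compete for the face of hydride delivery.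
- For one antipode the two influences are mismatched. This can erode the enantiomeric purity at C5 or stall the reaction near half conversion.
- Insertion into the trisubstituted alkene may also be slow.

The fallback takes the absolute configuration from resolution instead of catalysis and sets out from 9. An achiral ruthenium hydride, RuHCl(CO)(PPh3)3 in toluene at 80 °C, shifts the alkene and gives 10 together with its mirror-image series, the (5S)-vinyl acetal F1. The contraction of step 8 turns this racemate into 13 and the (2S,3S,4S)-aldehyde F2, and NaBH4 then gives 14 and the (2S,3R,4S)-alcohol F3. The racemic alcohol is separated by preparative chromatography on a cellulose tris(3,5-dimethylphenylcarbamate) phase. The route is rejoined at 14.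

**Step 8.** Two processes bound the temperature window.
- If equilibration through reopening of C2–C3 is too slow, the 2,3-cis isomer persists.
- If the medium is too forcing, the product ionises at the benzylic C2–O1 bond and the electron-rich ring B captures C2 irreversibly in a six-membered Friedel–Crafts closure.
- Traces of water would hydrolyse the vinyl acetal.

The fallback makes the C2–aryl bond by Grignard addition and closes the ring by etherification. It sets out from 10.
- Dilute aqueous HCl in THF hydrolyses the vinyl acetal to (4R)-4-{[4-(benzyloxy)-3,5-dimethoxyphenyl]methyl}oxolan-2-ol F4, with recovery of 8.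
- TEMPO/PhI(OAc)2 oxidises this to the (4R)-lactone F5.
- LiN(iPr)2 and then MeI at −78 °C methylate the enolate anti to the C4 side chain to give the (3R,4R)-trans-methyl lactone F6.
- iBu2AlH at −78 °C gives the methyl lactol F7.
- [4-(Benzyloxy)-3-methoxyphenyl]magnesium bromide F8, made from commercial 1-(benzyloxy)-4-bromo-2-methoxybenzene and Mg, opens F7 to the (2R,3R)-1,4-diol F9 as both carbinol epimers.
- Catalytic camphorsulfonic acid in CH2Cl2 at 0 °C ionises the benzylic alcohol, and the primary hydroxy group closes the oxolane trans to the C3 methyl group.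

The route is rejoined at 16, which makes steps 9 to 11 unnecessary.

**Step 5.** Transmetalation at the α-branched alkenylstannane may be slow. Homocoupling or solvolysis of the labile benzylic bromide, protodestannylation or cine substitution could then take over.

The fallback reverses the polarity of the coupling and masks the diol first. It sets out from 6.
- I2 in CH2Cl2 at 0 °C gives, with retention, (E)-2-iodobut-2-ene-1,4-diol F10.
- Acetalisation with 8 under the conditions of step 6 gives the 5-iodo-4,7-dihydro-1,3-dioxepine F11.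
- Bromide 4 is converted with Zn and LiCl in THF into [4-(benzyloxy)-3,5-dimethoxybenzyl]zinc bromide F12.
- Negishi coupling of F11 with F12 under PdCl2(dppf) in THF at rt forms the same C–C bond.

The route is rejoined at 9.

Further compounds
F1 | step 7 | (5S)-2-[4-(benzyloxy)-3-methoxyphenyl]-5-{[4-(benzyloxy)-3,5-dimethoxyphenyl]methyl}-4,5-dihydro-1,3-dioxepine | COc1cc(C2OC[C@@H](Cc3cc(OC)c(OCc4ccccc4)c(OC)c3)C=CO2)ccc1OCc1ccccc1
F2 | step 7 | (2S,3S,4S)-2-[4-(benzyloxy)-3-methoxyphenyl]-4-{[4-(benzyloxy)-3,5-dimethoxyphenyl]methyl}oxolane-3-carbaldehyde | COc1cc([C@H]2OC[C@@H](Cc3cc(OC)c(OCc4ccccc4)c(OC)c3)[C@@H]2C=O)ccc1OCc1ccccc1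
F3 | step 7 | [(2S,3R,4S)-2-[4-(benzyloxy)-3-methoxyphenyl]-4-{[4-(benzyloxy)-3,5-dimethoxyphenyl]methyl}oxolan-3-yl]methanol | COc1cc([C@H]2OC[C@@H](Cc3cc(OC)c(OCc4ccccc4)c(OC)c3)[C@@H]2CO)ccc1OCc1ccccc1
F4 | step 8 | (4R)-4-{[4-(benzyloxy)-3,5-dimethoxyphenyl]methyl}oxolan-2-ol (both anomers) | OC1OC[C@H](Cc2cc(OC)c(OCc3ccccc3)c(OC)c2)C1
F5 | step 8 | (4R)-4-{[4-(benzyloxy)-3,5-dimethoxyphenyl]methyl}oxolan-2-one | O=C1OC[C@H](Cc2cc(OC)c(OCc3ccccc3)c(OC)c2)C1
F6 | step 8 | (3R,4R)-4-{[4-(benzyloxy)-3,5-dimethoxyphenyl]methyl}-3-methyloxolan-2-one | O=C1OC[C@H](Cc2cc(OC)c(OCc3ccccc3)c(OC)c2)[C@H]1C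
F7 | step 8 | (3R,4R)-4-{[4-(benzyloxy)-3,5-dimethoxyphenyl]methyl}-3-methyloxolan-2-ol (both anomers) | OC1OC[C@H](Cc2cc(OC)c(OCc3ccccc3)c(OC)c2)[C@H]1C
F8 | step 8 | [4-(benzyloxy)-3-methoxyphenyl]magnesium bromide | COc1cc([Mg]Br)ccc1OCc1ccccc1
F9 | step 8 | (2R,3R)-1-[4-(benzyloxy)-3-methoxyphenyl]-3-{[4-(benzyloxy)-3,5-dimethoxyphenyl]methyl}-2-methylbutane-1,4-diol (both C1 epimers) | COc1cc(C(O)[C@H](C)[C@@H](Cc2cc(OC)c(OCc3ccccc3)c(OC)c2)CO)ccc1OCc1ccccc1
F10 | step 5 | (E)-2-iodobut-2-ene-1,4-diol (the two CH2OH groups cis) | OC/C(I)=C\CO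
F11 | step 5 | 2-[4-(benzyloxy)-3-methoxyphenyl]-5-iodo-4,7-dihydro-1,3-dioxepine (racemic at C2) | COc1cc(C2OCC=C(I)CO2)ccc1OCc1ccccc1
F12 | step 5 | [4-(benzyloxy)-3,5-dimethoxybenzyl]zinc bromide | COc1cc(C[Zn]Br)cc(OC)c1OCc1ccccc1
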